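## Retrosynthetic overview

1. Ring A is bought as 2,4-dihydroxyacetophenone 1. The two C-prenyl bonds are disconnected to prenyl bromide 2 (phenoxide C-alkylation through mono-prenyl ketone 3 to diprenyl ketone 4).
2. The C2–C3 bond (flavanone numbering) is disconnected to benzaldehyde 5, which brings ring B (Claisen–Schmidt condensation through aldol 6 to chalcone 7).
3. Key disconnection: the O1–C2 bond of target 8, formed last by an enantioselective 6-endo oxa-Michael closure of 7 that sets the only stereocentre (2S).
4. Ring order: rings A and B are bought intact; ring C (the pyranone) is the only ring made, in the final step.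

Assumption: the given SMILES is read as the (2S) enantiomer, and the enantiomer of the catalyst (from D- or L-tert-leucine) that delivers 2S is used in step 3; the sense of induction is to be established on the first run.

The step 3 catalyst is prepared beforehand by the Staudinger reaction of its azide precursor with tris(4-methoxyphenyl)phosphine and is not counted as a route compound.

## Route

Step 1
Reactants: 1 2,4-dihydroxyacetophenone; 2 prenyl bromide (1-bromo-3-methylbut-2-ene)
Product: 4 1-[2,4-dihydroxy-3,5-bis(3-methylbut-2-en-1-yl)phenyl]ethan-1-one, via mono-prenyl ketone 3 (not isolated)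
Conditions: 2 (2.5 equiv), KOH (3 equiv, 10% aq), 0 °C to rt, 24 h
Reagents that add atoms: none
Why: C-alkylation of an ambident phenoxide (SN2 at the primary allylic bromide; water hydrogen-bonds the phenoxide oxygens and disfavours O-alkylation) puts the first prenyl group at C-3 between the two oxygens to give 3 and the second at C-5, the only other position ortho or para to both oxygens; no stereocentre is formed.

Step 2
Reactants: 4 1-[2,4-dihydroxy-3,5-bis(3-methylbut-2-en-1-yl)phenyl]ethan-1-one; 5 benzaldehyde
Product: 7 (E)-1-[2,4-dihydroxy-3,5-bis(3-methylbut-2-en-1-yl)phenyl]-3-phenylprop-2-en-1-one, via aldol adduct 6 (not isolated)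
Conditions: 5 (1.5 equiv), KOH (10 equiv, 50% aq), EtOH, 0 °C to rt, 48 h; then cold 1 M HCl to pH 4
Reagents that add atoms: none
Why: Claisen–Schmidt condensation: the methyl ketone enolate adds to non-enolisable benzaldehyde to give aldol 6, which loses water by E1cB to the conjugated (E)-enone (thermodynamic geometry); in strong base the product stays open as its phenoxide, so no racemic flavanone forms, and the prenyl groups are inert to base.

Step 3
Reactants: 7 (E)-1-[2,4-dihydroxy-3,5-bis(3-methylbut-2-en-1-yl)phenyl]-3-phenylprop-2-en-1-one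
Product: 8 (2S)-7-hydroxy-6,8-bis(3-methylbut-2-en-1-yl)-2-phenyl-2,3-dihydro-4H-chromen-4-one (the target)
Conditions: 1-[3,5-bis(trifluoromethyl)phenyl]-3-[3,3-dimethyl-1-{[tris(4-methoxyphenyl)-λ5-phosphanylidene]amino}butan-2-yl]thiourea (10 mol%, the antipode that gives (2S)-8), 4 Å MS, PhMe (0.1 M), 0 °C, 24–48 h; AcOH quench at about 90% conversion
Reagents that add atoms: none
Why: Proposed new method: direct catalytic enantioselective 6-endo-trig intramolecular oxa-Michael addition of a non-activated, fully unprotected 2',4'-dihydroxychalcone (an isomerisation, so nothing is lost); the strongly basic iminophosphorane is protonated at once by the acidic 4'-OH, so every phenoxide in the flask is paired with the same chiral aminophosphonium cation, and proton shuffling between phenols supplies the minor but far more nucleophilic 2'-phenoxide tautomer, in which the intramolecular O–H···O=C bond that locks the unreactive conformer is gone; the thiourea N–H bonds then clamp the ketone oxygen (the enolate-to-be) while the P–N–H+ site holds the aryloxide oxygen, so the oxygen adds to one face of C-β inside a rigid chiral ion pair and sets C-2 as S under kinetic control, after which the enolate is C-protonated by the next phenol and the phenoxide chain goes on; there is no racemic background because neutral 7 does not cyclise in cold toluene, retro-oxa-Michael (E1cB) racemisation is slow because the only base present is a weakly basic hindered phenoxide, and base/hydrogen-bond catalysis leaves the acid-sensitive ortho-prenylphenol units untouched; closest known reaction types: bifunctional iminophosphorane-catalysed oxa- and sulfa-Michael additions to unactivated α,β-unsaturated esters and amides, and the quinine- or thiourea-catalysed cyclisation of simple or α-ester-activated 2'-hydroxychalcones.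

## Compound list

1 | 2,4-dihydroxyacetophenone | CC(=O)c1ccc(O)cc1O | starting material
2 | prenyl bromide (1-bromo-3-methylbut-2-ene) | CC(C)=CCBr | starting material
3 | 1-[2,4-dihydroxy-3-(3-methylbut-2-en-1-yl)phenyl]ethan-1-one | CC(=O)c1ccc(O)c(CC=C(C)C)c1O | intermediate
4 | 1-[2,4-dihydroxy-3,5-bis(3-methylbut-2-en-1-yl)phenyl]ethan-1-one | CC(=O)c1cc(CC=C(C)C)c(O)c(CC=C(C)C)c1O | intermediate
5 | benzaldehyde | O=Cc1ccccc1 | starting material
6 | 1-[2,4-dihydroxy-3,5-bis(3-methylbut-2-en-1-yl)phenyl]-3-hydroxy-3-phenylpropan-1-one (racemic aldol adduct) | OC(CC(=O)c1cc(CC=C(C)C)c(O)c(CC=C(C)C)c1O)c1ccccc1 | intermediate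
7 | (E)-1-[2,4-dihydroxy-3,5-bis(3-methylbut-2-en-1-yl)phenyl]-3-phenylprop-2-en-1-one | O=C(/C=C/c1ccccc1)c1cc(CC=C(C)C)c(O)c(CC=C(C)C)c1O | intermediate
8 | (2S)-7-hydroxy-6,8-bis(3-methylbut-2-en-1-yl)-2-phenyl-2,3-dihydro-4H-chromen-4-one | CC(C)=CCc1cc2c(c(CC=C(C)C)c1O)O[C@H](c1ccccc1)CC2=O | target

## Step count and risks

Total steps: 3. Longest linear sequence: 3 steps (1 → 4 → 7 → 8).

Steps most likely to fail:

**Step 3 (the proposed new method).** Risks: the catalyst rests as the unreactive 4'-phenoxide ion pair, so turnover may be slow; the ee may be insufficient or may erode by retro-oxa-Michael as the mixture nears equilibrium. Unreacted 7 is recycled in any case. Fallback with known chemistry, setting out from 7 and coming back at 8: 7 is cyclised without stereocontrol (NaOAc, EtOH, reflux) to rac-7-hydroxy-6,8-bis(3-methylbut-2-en-1-yl)-2-phenyl-2,3-dihydro-4H-chromen-4-one F1. This is resolved by preparative HPLC on an amylose tris(3,5-dimethylphenylcarbamate) phase (hexane/iPrOH) to give 8. The unwanted (2R)-7-hydroxy-6,8-bis(3-methylbut-2-en-1-yl)-2-phenyl-2,3-dihydro-4H-chromen-4-one F2 is reopened to 7 with KOH in aqueous EtOH and recycled.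

**Step 1.** Risk: a mixture of mono-C-prenyl, O-prenyl and 3,3-diprenyl dienone products, so only a modest yield of 4 (about 20–25% expected; mono-prenyl fractions are resubmitted). Fallback, setting out from 1 and coming back at 4: 1 is iodinated (I2, HIO3, aq. EtOH) to 1-(2,4-dihydroxy-3,5-diiodophenyl)ethan-1-one F3. Both phenols are protected (MOMCl, NaH, DMF, 0 °C) to give 1-[3,5-diiodo-2,4-bis(methoxymethoxy)phenyl]ethan-1-one F4. A twofold Stille coupling with tributyl(3-methylbut-2-en-1-yl)stannane (Pd(PPh3)4, DMF, 90 °C; linear prenyl transfer) gives 1-[2,4-bis(methoxymethoxy)-3,5-bis(3-methylbut-2-en-1-yl)phenyl]ethan-1-one F5. Acetal cleavage (HCl, MeOH, rt) then gives 4.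

**Step 2.** Risk: the doubly deprotonated ketone condenses slowly, and benzaldehyde is lost to the Cannizzaro reaction. Fallback, setting out from 4 and coming back at 7: the free 4-OH alone is protected (MOMCl, iPr2NEt, CH2Cl2, 0 °C; the chelated 2-OH stays free) to give 1-[2-hydroxy-4-(methoxymethoxy)-3,5-bis(3-methylbut-2-en-1-yl)phenyl]ethan-1-one F6. Claisen–Schmidt condensation with 5 (KOH, EtOH, rt) gives (E)-1-[2-hydroxy-4-(methoxymethoxy)-3,5-bis(3-methylbut-2-en-1-yl)phenyl]-3-phenylprop-2-en-1-one F7. Acetal cleavage (HCl, MeOH, rt) then gives 7.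

## Further compounds

F1 | step 3 | rac-7-hydroxy-6,8-bis(3-methylbut-2-en-1-yl)-2-phenyl-2,3-dihydro-4H-chromen-4-one | CC(C)=CCc1cc2c(c(CC=C(C)C)c1O)OC(c1ccccc1)CC2=O
F2 | step 3 | (2R)-7-hydroxy-6,8-bis(3-methylbut-2-en-1-yl)-2-phenyl-2,3-dihydro-4H-chromen-4-one | CC(C)=CCc1cc2c(c(CC=C(C)C)c1O)O[C@@H](c1ccccc1)CC2=O
F3 | step 1 | 1-(2,4-dihydroxy-3,5-diiodophenyl)ethan-1-one | CC(=O)c1cc(I)c(O)c(I)c1O
F4 | step 1 | 1-[3,5-diiodo-2,4-bis(methoxymethoxy)phenyl]ethan-1-one | CC(=O)c1cc(I)c(OCOC)c(I)c1OCOC
F5 | step 1 | 1-[2,4-bis(methoxymethoxy)-3,5-bis(3-methylbut-2-en-1-yl)phenyl]ethan-1-one | CC(=O)c1cc(CC=C(C)C)c(OCOC)c(CC=C(C)C)c1OCOC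
F6 | step 2 | 1-[2-hydroxy-4-(methoxymethoxy)-3,5-bis(3-methylbut-2-en-1-yl)phenyl]ethan-1-one | CC(=O)c1cc(CC=C(C)C)c(OCOC)c(CC=C(C)C)c1O
F7 | step 2 | (E)-1-[2-hydroxy-4-(methoxymethoxy)-3,5-bis(3-methylbut-2-en-1-yl)phenyl]-3-phenylprop-2-en-1-one | O=C(/C=C/c1ccccc1)c1cc(CC=C(C)C)c(OCOC)c(CC=C(C)C)c1O
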